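**Retrosynthetic overview**
1. The vanillate ester on O6 is cut last (Steglich coupling with phenol-silylated vanillic acid). The C8 carbinol comes from methyl addition to a C8 enone made by allylic oxidation beside C9=C10, the C6 alcohol from a hydroxyl-directed reduction, and the C4 carbinol from i-PrLi/CeCl3 addition to a C4 ketone.
2. Feature used: the seven-membered ring C1–C5–C6–C7–C8–C9–C10 carries the cis C9=C10 alkene beside quaternary C1 and an oxygen on C6 beside C5. With C6 as an enol this is a cyclohepta-1,4-diene (C9=C10, C5=C6), the pattern left by a cis-divinylcyclopropane that holds a temporary C5–C10 bond.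
3. Key disconnection: C7–C8 (with C5–C10 restored), taking the hydroazulenone silyl enol ether 13 back to the bicyclo[3.1.0]hexanone 12 with vinyl on C10 and 1-silyloxyvinyl on C5.
4. 12 comes from diazo diketone 9 by copper–bisoxazoline intramolecular cyclopropanation (sets C1); 9 comes from the acetylacetone dianion and a dienyl bromide built from acrolein.
5. Ring order: five-membered ring and cyclopropane together (step 6), then the seven-membered ring by ring expansion (step 8).

Key step: step 8

Remark on numbering: daucane numbering is used throughout (five-membered ring C1(CH3)–C2–C3–C4–C5; seven-membered ring C1–C5–C6–C7–C8–C9–C10); β is the face of the C1 methyl group.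
Remark on the ligand: the enantiomer of the bisoxazoline that delivers 10 as drawn is fixed in a first screen.

**Route**

Step 1
Reactants: 1 acrolein; 2 ethyl 2-(triphenylphosphoranylidene)propanoate
Product: 3 ethyl (2E)-2-methylpenta-2,4-dienoate
Conditions: CH2Cl2, 0 °C → rt
Reagents that add atoms: none
Why: Wittig olefination with a stabilised ylide, which reacts at the aldehyde of acrolein under neutral conditions and should give the E trisubstituted alkene (vinyl cis to methyl), the geometry that later places the vinyl group cis to the acetyl group on the cyclopropane.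

Step 2
Reactants: 3 ethyl (2E)-2-methylpenta-2,4-dienoate
Product: 4 (2E)-2-methylpenta-2,4-dien-1-ol
Conditions: i-Bu2AlH (2.2 equiv), CH2Cl2, −78 → 0 °C
Reagents that add atoms: none
Why: 1,2-Reduction of an α,β-unsaturated ester to the allylic alcohol with an aluminium hydride, which leaves the conjugated diene untouched.

Step 3
Reactants: 4 (2E)-2-methylpenta-2,4-dien-1-ol
Product: 5 (3E)-5-bromo-4-methylpenta-1,3-diene
Conditions: PBr3 (0.4 equiv), pyridine (cat.), Et2O, 0 °C; used at once as a solution
Reagents that add atoms: phosphorus tribromide, BrP(Br)Br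
Why: Bromination of a primary allylic alcohol through its bromophosphite (SN2 at the primary carbon), which keeps the conjugated E diene.

Step 4
Reactants: 6 acetylacetone; 5 (3E)-5-bromo-4-methylpenta-1,3-diene
Product: 8 (7E)-7-methyldeca-7,9-diene-2,4-dione, via acetylacetone dilithium dianion 7 (not isolated)
Conditions: LiN(i-Pr)2 (2.1 equiv), THF, 0 °C; then 5, 0 °C → rt
Reagents that add atoms: none
Why: γ-Alkylation of a 1,3-diketone dianion, in which the more basic terminal carbanion displaces the primary allylic bromide by SN2 and forms the C2–C3 bond.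

Step 5
Reactants: 8 (7E)-7-methyldeca-7,9-diene-2,4-dione
Product: 9 (7E)-3-diazo-7-methyldeca-7,9-diene-2,4-dione
Conditions: 4-acetamidobenzenesulfonyl azide, Et3N, MeCN, 0 °C → rt
Reagents that add atoms: 4-acetamidobenzenesulfonyl azide, CC(=O)Nc1ccc(cc1)S(=O)(=O)N=[N+]=[N-]
Why: Regitz diazo transfer to the active methylene of a 1,3-diketone.

Step 6
Reactants: 9 (7E)-3-diazo-7-methyldeca-7,9-diene-2,4-dione
Product: 10 (1S,5R,6R)-1-acetyl-6-ethenyl-5-methylbicyclo[3.1.0]hexan-2-one (acetyl, methyl and ethenyl mutually cis on the cyclopropane)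
Conditions: [Cu(MeCN)4]PF6 (5 mol%), t-Bu-box [2,2′-(propane-2,2-diyl)bis(4-tert-butyl-4,5-dihydrooxazole), 6 mol%, using the enantiomer that gives the drawn configuration of 10], PhMe, 50 °C, slow addition of 9
Reagents that add atoms: none
Why: Copper–bisoxazoline-catalysed intramolecular cyclopropanation of a 2-diazo-1,3-dicarbonyl compound: the copper carbene adds to the proximal trisubstituted alkene (five-ring closure beats seven-ring closure at the terminal alkene), the stereospecific addition to the E alkene puts vinyl cis to acetyl, the cis ring fusion puts the C1 methyl on the same face, and the chiral ligand chooses the alkene face and so the absolute configuration of C1 (C5 and C10 follow).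

Step 7
Reactants: 10 (1S,5R,6R)-1-acetyl-6-ethenyl-5-methylbicyclo[3.1.0]hexan-2-one
Product: 12 (1S,5R,6R)-1-[1-(tert-butyldimethylsilyloxy)ethenyl]-6-ethenyl-5-methylbicyclo[3.1.0]hexan-2-one, via lithium enolate 11 (not isolated)
Conditions: LiN(i-Pr)2 (1.1 equiv), THF, −78 °C; then TBSOTf, −78 °C; cold NaHCO3 work-up, used crude
Reagents that add atoms: tert-butyldimethylsilyl trifluoromethanesulfonate, CC(C)(C)[Si](C)(C)OS(=O)(=O)C(F)(F)F
Why: Kinetic enolisation and O-silylation, in which the amide base should take a proton from the acetyl methyl group (the least substituted α-position) in preference to the ring C3 methylene; any ring enol ether cannot rearrange and is returned to 10 by hydrolysis.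

Step 8
Reactants: 12 (1S,5R,6R)-1-[1-(tert-butyldimethylsilyloxy)ethenyl]-6-ethenyl-5-methylbicyclo[3.1.0]hexan-2-one
Product: 13 (3aR)-8-(tert-butyldimethylsilyloxy)-3a-methyl-3,3a,6,7-tetrahydroazulen-1(2H)-one (daucane numbering: C4 ketone, C5=C6–OTBS, cis C9=C10, C7 and C8 methylene)
Conditions: PhMe (degassed, base-rinsed glassware), 80–100 °C
Reagents that add atoms: none
Why: This is a thermal [3,3]-sigmatropic rearrangement of a cis-1,2-divinylcyclopropane, the silyl enol ether variant of the divinylcyclopropane–cycloheptadiene (Cope) rearrangement, running through a boat transition state with both vinyl groups folded over the three-membered ring. It breaks the temporary C5–C10 cyclopropane bond and joins the two methylene termini C7 and C8, so the seven-membered ring C1–C5–C6–C7–C8–C9–C10 closes by C7–C8 σ-bond formation in a ring expansion made irreversible by release of cyclopropane strain. No stereocentre is formed: the boat geometry fixes C9=C10 as cis and the C5=C6 enol ether with O6 cis to C4, and quaternary C1 is untouched, so its configuration from step 6 is carried over. The selectivity needed is the cis relationship of the vinyl group on C10 and the silyloxyvinyl group on C5, which the stereospecific cyclopropanation of the E alkene has already built in. The C1 methyl group lies on the same face as both vinyl groups and crowds the boat, so more heat is expected than for an unsubstituted case, but the competing homodienyl 1,5-hydrogen shift from that methyl group should have a clearly higher barrier. The enol ether keeps C6 masked (the form with the ketone in the five-membered ring and the double bond exocyclic to it should be the favoured silatropic isomer), so only the C4 ketone is free for the next step.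

Step 9
Reactants: 13 (3aR)-8-(tert-butyldimethylsilyloxy)-3a-methyl-3,3a,6,7-tetrahydroazulen-1(2H)-one
Product: 14 tertiary alcohol (4β-OH, 4α-isopropyl, 1β-methyl, C5=C6–OTBS, C9=C10)
Conditions: i-PrLi, CeCl3, THF, −78 °C; pH 7 buffer quench, used crude
Reagents that add atoms: isopropyllithium, [Li]C(C)C
Why: 1,2-Addition of an organocerium reagent to a vinylogous silyl ester (cerium suppresses enolisation, β-hydride reduction and conjugate addition), with C4 set by attack on the α face, anti to the angular C1 methyl that stands over the β face of the flat cyclopentenone, whereas vinylic C10 on the α side turns its ring bond away from C4.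

Step 10
Reactants: 14 tertiary alcohol (4β-OH, 4α-isopropyl, C5=C6–OTBS)
Product: 16 β-hydroxy ketone (4β-OH, 4α-isopropyl, 5α-H trans-fused, C6 ketone, C9=C10), via tetrabutylammonium enolate 15 (not isolated)
Conditions: Bu4NF, AcOH (1:1), THF, −20 → 0 °C
Reagents that add atoms: none
Why: Fluoride cleavage of the silyl enol ether under acetic acid buffering, which avoids acid-promoted loss of the C4 hydroxyl (Stork–Danheiser-type transposition) and base-promoted retro-aldol; C5 is set by C-protonation and, being epimerisable α to the C6 ketone, should settle as the trans-fused isomer (H on the α face), in which C6 is trans to the isopropyl group and its carbonyl is hydrogen-bonded to the cis C4 hydroxyl.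

Step 11
Reactants: 16 β-hydroxy ketone (4β-OH, 5α-H, C6 ketone)
Product: 17 diol (4β-OH, 6α-OH, 5α-H, C9=C10)
Conditions: Me4NBH(OAc)3, MeCN/AcOH, −30 °C
Reagents that add atoms: none
Why: Evans–Saksena directed reduction, in which the C4 hydroxyl exchanges onto boron and delivers hydride to the β face of the C6 carbonyl through a six-membered transition state, giving the 4,6-anti diol with the C6 hydroxyl α, against the intrinsic preference for attack anti to the angular methyl.

Step 12
Reactants: 17 diol (4β-OH, 6α-OH)
Product: 18 6α-triethylsilyl ether (4β-OH free)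
Conditions: TESCl, imidazole, DMF, 0 °C
Reagents that add atoms: chlorotriethylsilane, CC[Si](CC)(CC)Cl
Why: Selective silylation of the secondary C6 alcohol, the tertiary C4 alcohol being inert to TESCl/imidazole.

Step 13
Reactants: 18 6α-triethylsilyl ether
Product: 19 C8 enone (C8=O conjugated with C9=C10, 6α-OTES, 4β-OH)
Conditions: Rh2(cap)4 (dirhodium tetracaprolactamate, 1 mol%), t-BuOOH (5 equiv), K2CO3 (0.5 equiv), CH2Cl2, rt
Reagents that add atoms: tert-butyl hydroperoxide, CC(C)(C)OO
Why: Allylic C–H oxidation with a dirhodium caprolactamate/hydroperoxide system, where C8 is the only allylic methylene (the other allylic atom, C1, is quaternary) and the allyl radical should be oxygenated at the unhindered C8 terminus to give the enone.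

Step 14
Reactants: 19 C8 enone
Product: 20 tertiary allylic alcohol (8β-OH, 8α-methyl, 6α-OTES, 4β-OH, C9=C10)
Conditions: MeMgBr (3 equiv), CeCl3, THF, −78 °C
Reagents that add atoms: methylmagnesium bromide, C[Mg]Br
Why: 1,2-Addition of a methylcerium reagent to an enone, with C8 set by attack on the α face because the pseudoaxial C1 methyl lies across the C9=C10 bond over the β face of the carbonyl, so the new hydroxyl ends up β.

Step 15
Reactants: 20 tertiary allylic alcohol (6α-OTES)
Product: 21 (1R,4R,5S,6S,8S)-dauc-9-ene-4,6,8-triol (4β,6α,8β)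
Conditions: Bu4NF, AcOH, THF, 0 °C → rt
Reagents that add atoms: none
Why: Fluoride cleavage of the triethylsilyl ether under buffered conditions that leave the tertiary allylic alcohol intact.

Step 16
Reactants: 22 vanillic acid
Product: 24 4-(tert-butyldimethylsilyloxy)-3-methoxybenzoic acid, via bis-silylated vanillic acid 23 (not isolated)
Conditions: TBSCl (2.2 equiv), imidazole, DMF, rt; then AcOH/THF/H2O, rt
Reagents that add atoms: tert-butyldimethylsilyl chloride, CC(C)(C)[Si](C)(C)Cl
Why: Silylation of phenol and acid followed by selective hydrolysis of the labile silyl ester, which leaves the aryl silyl ether in place.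

Step 17
Reactants: 21 (1R,4R,5S,6S,8S)-dauc-9-ene-4,6,8-triol; 24 4-(tert-butyldimethylsilyloxy)-3-methoxybenzoic acid
Product: 25 6-O-[4-(tert-butyldimethylsilyloxy)-3-methoxybenzoyl] ester of 21
Conditions: DCC, DMAP, CH2Cl2, rt
Reagents that add atoms: none
Why: Steglich esterification, in which only the secondary C6 hydroxyl is acylated (both tertiary alcohols are inert) and C6 keeps its configuration because its C–O bond is not broken.

Step 18
Reactants: 25 silyl-protected ester
Product: 26 (1R,4R,5S,6S,8S)-4,8-dihydroxydauc-9-en-6-yl 4-hydroxy-3-methoxybenzoate (CNP0243386.2)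
Conditions: Bu4NF, AcOH, THF, 0 °C
Reagents that add atoms: none
Why: Fluoride cleavage of the aryl silyl ether, which is much faster than any reaction of the benzoate ester or the tertiary alcohols.

**Compound list**
1 | acrolein | C=CC=O | starting material
2 | ethyl 2-(triphenylphosphoranylidene)propanoate | CCOC(=O)C(C)=P(c1ccccc1)(c1ccccc1)c1ccccc1 | starting material
3 | ethyl (2E)-2-methylpenta-2,4-dienoate | C=C/C=C(\C)C(=O)OCC | intermediate
4 | (2E)-2-methylpenta-2,4-dien-1-ol | C=C/C=C(\C)CO | intermediate
5 | (3E)-5-bromo-4-methylpenta-1,3-diene | C=C/C=C(\C)CBr | intermediate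
6 | acetylacetone | CC(=O)CC(C)=O | starting material
7 | acetylacetone dilithium dianion | [Li+].[Li+].C=C([O-])C=C(C)[O-] | intermediate
8 | (7E)-7-methyldeca-7,9-diene-2,4-dione | CC(=O)CC(=O)CC/C(C)=C/C=C | intermediate
9 | (7E)-3-diazo-7-methyldeca-7,9-diene-2,4-dione | CC(=O)C(=[N+]=[N-])C(=O)CC/C(C)=C/C=C | intermediate
10 | (1S,5R,6R)-1-acetyl-6-ethenyl-5-methylbicyclo[3.1.0]hexan-2-one | C=C[C@@H]1[C@@]2(C)CCC(=O)[C@@]12C(C)=O | intermediate
11 | lithium enolate of the acetyl group of 10 | C=C[C@@H]1[C@@]2(C)CCC(=O)[C@@]12C(=C)[O-].[Li+] | intermediate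
12 | (1S,5R,6R)-1-[1-(tert-butyldimethylsilyloxy)ethenyl]-6-ethenyl-5-methylbicyclo[3.1.0]hexan-2-one | C=C[C@@H]1[C@@]2(C)CCC(=O)[C@@]12C(=C)O[Si](C)(C)C(C)(C)C | intermediate
13 | (3aR)-8-(tert-butyldimethylsilyloxy)-3a-methyl-3,3a,6,7-tetrahydroazulen-1(2H)-one | CC(C)(C)[Si](C)(C)OC1=C2C(=O)CC[C@]2(C)C=CCC1 | intermediate
14 | tertiary alcohol, 4β-OH, 4α-isopropyl, C5=C6–OTBS, C9=C10 | CC(C)(C)[Si](C)(C)OC1=C2[C@](O)(C(C)C)CC[C@]2(C)C=CCC1 | intermediate
15 | tetrabutylammonium C6 enolate of 16 | [O-]C1=C2[C@](O)(C(C)C)CC[C@]2(C)C=CCC1.CCCC[N+](CCCC)(CCCC)CCCC | intermediate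
16 | β-hydroxy ketone, 4β-OH, 5α-H, C6 ketone, C9=C10 | O=C1CCC=C[C@@]2(C)CC[C@@](O)(C(C)C)[C@H]12 | intermediate
17 | diol, 4β-OH, 6α-OH, C9=C10 | O[C@H]1CCC=C[C@@]2(C)CC[C@@](O)(C(C)C)[C@H]12 | intermediate
18 | 6α-triethylsilyl ether of 17 | CC[Si](CC)(CC)O[C@H]1CCC=C[C@@]2(C)CC[C@@](O)(C(C)C)[C@H]12 | intermediate
19 | C8 enone, 6α-OTES, 4β-OH | CC[Si](CC)(CC)O[C@H]1CC(=O)C=C[C@@]2(C)CC[C@@](O)(C(C)C)[C@H]12 | intermediate
20 | 8β-hydroxy-8α-methyl adduct, 6α-OTES, 4β-OH | CC[Si](CC)(CC)O[C@H]1C[C@](C)(O)C=C[C@@]2(C)CC[C@@](O)(C(C)C)[C@H]12 | intermediate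
21 | (1R,4R,5S,6S,8S)-dauc-9-ene-4,6,8-triol | O[C@H]1C[C@](C)(O)C=C[C@@]2(C)CC[C@@](O)(C(C)C)[C@H]12 | intermediate
22 | vanillic acid | COc1cc(C(=O)O)ccc1O | starting material
23 | tert-butyldimethylsilyl 4-(tert-butyldimethylsilyloxy)-3-methoxybenzoate | COc1cc(C(=O)O[Si](C)(C)C(C)(C)C)ccc1O[Si](C)(C)C(C)(C)C | intermediate
24 | 4-(tert-butyldimethylsilyloxy)-3-methoxybenzoic acid | COc1cc(C(=O)O)ccc1O[Si](C)(C)C(C)(C)C | intermediate
25 | 6-O-[4-(tert-butyldimethylsilyloxy)-3-methoxybenzoyl] ester of 21 | COc1cc(C(=O)O[C@H]2C[C@](C)(O)C=C[C@@]3(C)CC[C@@](O)(C(C)C)[C@H]23)ccc1O[Si](C)(C)C(C)(C)C | intermediate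
26 | (1R,4R,5S,6S,8S)-4,8-dihydroxydauc-9-en-6-yl 4-hydroxy-3-methoxybenzoate | COc1cc(C(=O)O[C@H]2C[C@](C)(O)C=C[C@@]3(C)CC[C@@](O)(C(C)C)[C@H]23)ccc1O | target

**Step count**
Total: 18 steps. Longest linear sequence: 17 steps (steps 1–15, 17, 18, from acrolein); step 16 is a one-step side branch.

**Steps most likely to fail**

Step 6. The diacceptor copper carbene carries two similar acyl groups, so enantioface discrimination may be poor, and the Lewis-acidic catalyst may open the activated vinylcyclopropane once it has formed. The fallback sets out from 9 and comes back at 12, bypassing 10. The acetyl group of 9 is silylated first (TBSOTf, Et3N, CH2Cl2, 0 °C) to the silyloxyvinyl diazo ketone F1, which makes the carbene a donor–acceptor vinylcarbene. Rh2(PTAD)4 (dirhodium tetrakis[(1-adamantyl)(N-phthalimido)acetate], of the handedness required for 12) in hexane/PhMe at −40 °C → rt then cyclopropanates the same E alkene intramolecularly, a carbene class for which chiral dirhodium carboxylates give dependable induction. This delivers 12 directly, which may already go on to 13 in the same flask.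

Step 9. The two faces of the C4 carbonyl differ only by a methyl group versus a vinylic carbon on C1, so facial selectivity may be low, and the tertiary allylic alcohol next to the enol ether may ionise during work-up. The fallback sets out from 14 (either C4 epimer or the mixture) and comes back at 16, and it is stereoconvergent:
- Mild acid (oxalic acid, wet CH2Cl2) converts 14 by Stork–Danheiser transposition into the enone F2 (C6 ketone, C4=C5 bearing the isopropyl group), which erases C4.
- Luche reduction (NaBH4, CeCl3·7H2O, MeOH, −40 °C), anti to the angular methyl, gives the 6β allylic alcohol F3.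
- VO(acac)2/t-BuOOH epoxidises the tetrasubstituted C4=C5 alkene on the hydroxyl (β) face to give the epoxy alcohol F4.
- Dess–Martin oxidation gives the epoxy ketone F5.
- SmI2 (THF/MeOH, −78 °C) cleaves the C5–O bond and returns 16 with the 4β-hydroxyl, C5 again settling trans.

Step 14. The bias at C8 comes from a methyl group four atoms away, so the nucleophile may attack the wrong face of the carbonyl, and enolisation toward C7 could expel the β-silyloxy group. The fallback sets out from 19 and comes back at 20, and it swaps the roles of carbon and oxygen. Wittig methylenation (Ph3P=CH2, THF, 0 °C) gives the exocyclic diene F6. Epoxidation of the 1,1-disubstituted exocyclic alkene (mCPBA, NaHCO3, CH2Cl2, 0 °C) uses the face that the carbon nucleophile had preferred, so oxygen is placed β, giving the spiro-epoxide F7. LiBEt3H opens it at the CH2 terminus to give 20.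

**Further compounds**
F1 | step 6 | (7E)-2-(tert-butyldimethylsilyloxy)-3-diazo-7-methyldeca-1,7,9-trien-4-one | C=C(O[Si](C)(C)C(C)(C)C)C(=[N+]=[N-])C(=O)CC/C(C)=C/C=C
F2 | step 9 | transposed enone, C6 ketone, C4=C5 with isopropyl on C4, C9=C10 | CC(C)C1=C2C(=O)CCC=C[C@@]2(C)CC1
F3 | step 9 | 6β allylic alcohol of F2 | CC(C)C1=C2[C@H](O)CCC=C[C@@]2(C)CC1
F4 | step 9 | 4β,5β-epoxy 6β-alcohol | CC(C)[C@]12CC[C@]3(C)C=CCC[C@@H](O)[C@]13O2
F5 | step 9 | 4β,5β-epoxy C6 ketone | CC(C)[C@]12CC[C@]3(C)C=CCCC(=O)[C@]13O2
F6 | step 14 | C8 exocyclic methylene diene, 6α-OTES, 4β-OH | CC[Si](CC)(CC)O[C@H]1CC(=C)C=C[C@@]2(C)CC[C@@](O)(C(C)C)[C@H]12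
F7 | step 14 | C8 spiro-epoxide with oxygen β, 6α-OTES, 4β-OH | CC[Si](CC)(CC)O[C@H]1C[C@@]3(CO3)C=C[C@@]2(C)CC[C@@](O)(C(C)C)[C@H]12
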